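The numbers in the tables were generated by integration from invented constants; noise was put on by code.

2.10 mM is the number I carry from flask to flask: I call it the dissolved supply, the amount of solid first end groups that leaves the solid in 50 min, taken as the mean of the last readings of the maple and birch runs.

| flask | solid first end groups | second end groups | temperature | remark | time |
|---|---|---|---|---|---|
| maple | 0.010 M | 3.5 mM (fed, over 50 min) | −25 °C | run made earlier |  |
| birch | 0.010 M | 12 mM (fed, over 50 min) | −14 °C | run made earlier |  |
| Tuesday's | 0.010 M | 3.00 mM | −20 °C | everything together at the start | 50 min |
| Wednesday's | 0.010 M | 10.0 mM (fed, over 50 min) | −20 °C |  | 50 min |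

| run | time / min | links / % | solid first end groups / % |
|---|---|---|---|
| maple | 4.00 | 0 | 101 |
| maple | 6.00 | 3 | 93 |
| maple | 12.0 | 0 | 92 |
| maple | 20.0 | 2 | 94 |
| maple | 30.0 | 2 | 89 |
| maple | 50.0 | 4 | 80 |
| birch | 3.00 | 1 | 99 |
| birch | 10.0 | 2 | 90 |
| birch | 20.0 | 7 | 90 |
| birch | 25.0 | 6 | 86 |
| birch | 40.0 | 16 | 79 |
| birch | 50.0 | 20 | 78 |

(each reading ± 2 percentage points)

- at the start none of the solid first end groups is in solution
- what has only dissolved of solid first end groups counts as not reacted

- the winner by amount of links, in percent of the solid first end groups charged; "neither" if no more than 2 percentage points parts them (Tuesday's / Wednesday's / neither)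
- how much links is there at the end, in percent of the solid first end groups charged: Tuesday's
- how much links is there at the end, in percent of the solid first end groups charged: Wednesday's

Those two last readings lie 2 percentage points apart, each good to 2 points, although maple ran at −25 °C with 3.5 mM of second end groups and birch at −14 °C with 12 mM. My bench rule is therefore to carry that supply over to Tuesday's and to Wednesday's and to hold links under it, which on 0.010 M makes a ceiling of 21.0% for each of them.

The rule gives a ceiling and not a yield, and its border shows in the capture, which is links over solid lost: as read, 0.909 in the birch run but 0.200 in the maple run. The capture follows the ratio of second end groups charged to supply, 5.71 for birch and 1.67 for maple, though temperature moves with it there. Tuesday's stands at 1.43 and Wednesday's at 4.76, both at a temperature between the two runs, so I expect Wednesday's to win, with links between 4.20% and 19.1%.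

The forecast names Wednesday's, with 10% for Tuesday's and 15% for Wednesday's, on the ground that “dissolution looks rate-limiting and roughly independent of the second end groups”; my bracket is wider and commits to no single value.

The flask gives Wednesday's, with 8.72% for Tuesday's and 14.6% for Wednesday's.

    first end groups + second end groups → links + released group (k = 10.0 M⁻¹ min⁻¹, Ea = 57.0 kJ mol⁻¹)
    2 first end groups → self-condensation product (k = 0.400 M⁻¹ min⁻¹, Ea = 40.0 kJ mol⁻¹)
    solid first end groups ⇌ first end groups, rate k3*(cs3 - [first end groups]) while solid is left; crystals form when [first end groups] > cs3 (solubility = 2.10 mM, k = 0.0270 min⁻¹)
    (constants at −20 °C)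

Wednesday's links come to 1.46 mM, a capture of 0.695 of the supply. The neighbouring flask is Wednesday's with 0.025 M of solid first end groups, so taking the same supply makes a ceiling of 8.40% of that larger charge, and the same capture reckons links at 5.84%. The neighbouring flask gives 5.85% of links, with 91.8% of its solid first end groups still solid, and its released group stands at 0.00146 M, against 0.00146 M in Wednesday's.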